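**Plan**

- Retrosynthesis: C2 of the isoflavone (the O1–C2 and C2–C3 bonds of ring C) is removed to leave a symmetric 2,4,6-trihydroxydeoxybenzoin. Ring A is then cut at C4a–C5 to an open-chain methyl 3,5,7-triketo ester.
- The chain is cut between its C6 and C7 into a 2,4-diprenyl-3,5-diketo ester and a ring B arylacetic N-methoxy-N-methylamide. The chromene on ring B goes back to an aryl 1,1-dimethylpropargyl ether.
- Enabling feature: ring A (C4a, C5, C6, C7, C8, C8a) is a fully substituted acylphloroglucinol. Its oxygen-bearing carbons (C5, C7, C8a) alternate with carbon-substituted ones (C4a acyl, C6 and C8 prenyl), which is the pattern of a folded triketo ester alkylated at its two methine carbons.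
- Forward: the chain is made from methyl acetoacetate by two prenylations and one acetylation. Ring B with its chromene ring is made from 2,4-dihydroxyphenylacetic acid. The two are joined by polyanion acylation; ring A then closes by Claisen condensation, ring C closes with a one-carbon amide acetal, and the methoxymethyl (MOM) ether is removed last.
- Stereochemistry: the target has no stereocentre and no stereogenic double bond. The two methine centres of the chain are carried as mixtures and vanish when ring A aromatises.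

Key step: step 10

Assumption: compounds 4, 5 and 14 are mixtures of stereoisomers and keto–enol tautomers and are used as such. Chain locants C1–C8 of 5 and 14 count from the ester carbon.

**Route**

Step 1
Reactants: 1 methyl 3-oxobutanoate (methyl acetoacetate); 2 1-bromo-3-methylbut-2-ene
Product: 3 methyl 7-methyl-3-oxooct-6-enoate
Conditions: LiN(iPr)2 (2.05 equiv), THF, 0 °C; then 2, 0 °C → rt; aq. NH4Cl
Reagents that add atoms: none
Why: β-Keto ester dianion alkylation, in which the last-formed, least stabilised γ-carbanion displaces the allylic bromide (SN2) so that only the terminal methyl is prenylated; no stereocentre is formed.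

Step 2
Reactants: 3 methyl 7-methyl-3-oxooct-6-enoate; 2 1-bromo-3-methylbut-2-ene
Product: 4 methyl 7-methyl-2-(3-methylbut-2-en-1-yl)-3-oxooct-6-enoate (racemic)
Conditions: K2CO3, acetone, reflux
Reagents that add atoms: none
Why: Enolate C-alkylation of a β-keto ester at its doubly activated C2 with a reactive allylic bromide; the new C2 centre forms racemic and is erased in step 10.

Step 3
Reactants: 4 methyl 7-methyl-2-(3-methylbut-2-en-1-yl)-3-oxooct-6-enoate
Product: 5 methyl 2,4-bis(3-methylbut-2-en-1-yl)-3,5-dioxohexanoate (stereoisomer and tautomer mixture)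
Conditions: LiN(iPr)2 (2.05 equiv), THF, −78 → 0 °C; then MeC(O)N(OMe)Me, −78 → 0 °C; aq. NH4Cl
Reagents that add atoms: N-methoxy-N-methylacetamide, CC(=O)N(C)OC
Why: γ-C-Acylation of the α,γ-dianion of a β-keto ester by an N-methoxy-N-methylamide, whose chelated tetrahedral adduct releases the acidic 1,3-diketone only on work-up; the C4 centre forms unselectively and is erased in step 10.

Step 4
Reactants: 6 (2,4-dihydroxyphenyl)acetic acid
Product: 7 6-hydroxy-1-benzofuran-2(3H)-one
Conditions: p-TsOH·H2O (cat.), toluene, reflux, azeotropic removal of water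
Reagents that add atoms: none
Why: Acid-catalysed lactonisation (intramolecular Fischer esterification) of a 2-hydroxyphenylacetic acid ties up the ortho hydroxyl in a five-membered lactone and leaves only the para hydroxyl free.

Step 5
Reactants: 7 6-hydroxy-1-benzofuran-2(3H)-one
Product: 8 6-(methoxymethoxy)-1-benzofuran-2(3H)-one
Conditions: MeOCH2Cl, iPr2NEt, CH2Cl2, 0 °C → rt
Reagents that add atoms: chloromethyl methyl ether, COCCl
Why: O-Alkylation of the only free phenol with an α-chloro ether under a tertiary amine gives the MOM acetal, which tolerates the amide bases, alkoxide and heat used later.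

Step 6
Reactants: 8 6-(methoxymethoxy)-1-benzofuran-2(3H)-one
Product: 9 2-[2-hydroxy-4-(methoxymethoxy)phenyl]-N-methoxy-N-methylacetamide
Conditions: MeNH(OMe), AlMe3, CH2Cl2, 0 °C → rt; aq. KNaC4H4O6
Reagents that add atoms: N,O-dimethylhydroxylamine, CNOC
Why: Aluminium amide aminolysis of a lactone: the dimethylaluminium amide opens the activated aryl ester to the N-methoxy-N-methylamide and frees the ortho phenol that will carry the chromene oxygen.

Step 7
Reactants: 9 2-[2-hydroxy-4-(methoxymethoxy)phenyl]-N-methoxy-N-methylacetamide; 10 3-chloro-3-methylbut-1-yne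
Product: 11 N-methoxy-2-[4-(methoxymethoxy)-2-[(2-methylbut-3-yn-2-yl)oxy]phenyl]-N-methylacetamide
Conditions: CuCl2·2H2O (cat.), DBU, MeCN, 0 °C → rt
Reagents that add atoms: none
Why: Copper-catalysed O-propargylation of a phenol by a tertiary propargylic chloride gives the aryl 1,1-dimethylpropargyl ether without C-alkylation.

Step 8
Reactants: 11 N-methoxy-2-[4-(methoxymethoxy)-2-[(2-methylbut-3-yn-2-yl)oxy]phenyl]-N-methylacetamide
Product: 13 N-methoxy-2-[5-(methoxymethoxy)-2,2-dimethyl-2H-chromen-8-yl]-N-methylacetamide, via ortho-allenylphenol 12 (not isolated)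
Conditions: o-xylene, 140 °C
Reagents that add atoms: none
Why: Aromatic propargyl Claisen rearrangement to the only free ortho carbon (between the two oxygens) gives the ortho-allenylphenol, which closes the 2,2-dimethyl-2H-chromene by 1,5-hydrogen shift and oxa-6π electrocyclisation; the other ortho position is blocked by the side chain.

Step 9
Reactants: 5 methyl 2,4-bis(3-methylbut-2-en-1-yl)-3,5-dioxohexanoate; 13 N-methoxy-2-[5-(methoxymethoxy)-2,2-dimethyl-2H-chromen-8-yl]-N-methylacetamide
Product: 14 methyl 8-[5-(methoxymethoxy)-2,2-dimethyl-2H-chromen-8-yl]-2,4-bis(3-methylbut-2-en-1-yl)-3,5,7-trioxooctanoate (stereoisomer and tautomer mixture, used crude)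
Conditions: LiN(iPr)2 (3.0 equiv on 5), THF, 0 °C; then 13 (0.8 equiv), −78 → 0 °C; aq. NH4Cl
Reagents that add atoms: none
Why: Terminal C-acylation of a β-polycarbonyl polyanion: the trianion of the 3,5-diketo ester reacts at its last-formed C6 carbanion with the N-methoxy-N-methylamide, whose stable lithium chelate prevents over-addition while the ester is masked as its enolate.

Step 10
Reactants: 14 methyl 8-[5-(methoxymethoxy)-2,2-dimethyl-2H-chromen-8-yl]-2,4-bis(3-methylbut-2-en-1-yl)-3,5,7-trioxooctanoate
Product: 15 2-[5-(methoxymethoxy)-2,2-dimethyl-2H-chromen-8-yl]-1-[2,4,6-trihydroxy-3,5-bis(3-methylbut-2-en-1-yl)phenyl]ethan-1-one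
Conditions: NaOMe (4 equiv), MeOH, 65 °C, argon; then AcOH
Reagents that add atoms: none
Why: NaOMe ionises first the only unsubstituted 1,3-dicarbonyl methylene (chain C6, between the C5 and C7 carbonyls); this enolate carbon adds to the C1 ester carbonyl, methoxide is expelled, and the 2-acyl-4,6-diprenylcyclohexane-1,3,5-trione enolises three times to the benzene-1,3,5-triol, whose phenoxide makes the sequence irreversible. The closest known reaction is the strong-base Claisen (Dieckmann-type) cyclisation of 3,5,7-triketo esters to acylphloroglucinols. Ring A closes in a 6-exo-trig (6-enolexo) mode, the new bond being C4a–C5 in isoflavone numbering. No stereocentre is created, and the C2 and C4 centres of the chain become sp2 ring carbons, so their mixed configuration does not matter. The step needs Claisen closure to win over aldol closure: attack of C2 on the C7 ketone would give a ring with a quaternary carbon that cannot aromatise and can revert by retro-aldol, the C7 carbonyl is deactivated as part of the C5–C7 enolate under a non-chelating sodium counter-ion, and attack of the benzylic C8 on the C3 ketone is disfavoured because C8 is the least acidic site and C3 lies between two branched carbons. The product is symmetric about the acyl group, so either ortho hydroxyl can close ring C.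

Step 11
Reactants: 15 2-[5-(methoxymethoxy)-2,2-dimethyl-2H-chromen-8-yl]-1-[2,4,6-trihydroxy-3,5-bis(3-methylbut-2-en-1-yl)phenyl]ethan-1-one
Product: 17 5,7-dihydroxy-3-[5-(methoxymethoxy)-2,2-dimethyl-2H-chromen-8-yl]-6,8-bis(3-methylbut-2-en-1-yl)-4H-chromen-4-one, via enaminone 16 (not isolated)
Conditions: Me2NCH(OMe)2 (3 equiv), THF, 60 °C
Reagents that add atoms: N,N-dimethylformamide dimethyl acetal, COC(OC)N(C)C
Why: Isoflavone synthesis from a 2-hydroxydeoxybenzoin with an amide acetal: condensation at the activated methylene gives the enaminone, an ortho hydroxyl adds to its β-carbon and dimethylamine is lost to close ring C; the two ortho hydroxyls are equivalent, so only one isoflavone can form.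

Step 12
Reactants: 17 5,7-dihydroxy-3-[5-(methoxymethoxy)-2,2-dimethyl-2H-chromen-8-yl]-6,8-bis(3-methylbut-2-en-1-yl)-4H-chromen-4-one
Product: 18 Kanzonol L, 5,7-dihydroxy-3-(5-hydroxy-2,2-dimethyl-2H-chromen-8-yl)-6,8-bis(3-methylbut-2-en-1-yl)-4H-chromen-4-one
Conditions: HCl (3 M aq.), MeOH, 40 °C
Reagents that add atoms: none
Why: Acid-catalysed acetal exchange (methanolysis) of the phenolic MOM ether, which should be faster under these mild conditions than protonation of the prenyl and chromene double bonds.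

**Compound list**

1 | methyl 3-oxobutanoate (methyl acetoacetate) | COC(=O)CC(C)=O | starting material
2 | 1-bromo-3-methylbut-2-ene | CC(C)=CCBr | starting material
3 | methyl 7-methyl-3-oxooct-6-enoate | COC(=O)CC(=O)CCC=C(C)C | intermediate
4 | methyl 7-methyl-2-(3-methylbut-2-en-1-yl)-3-oxooct-6-enoate (racemic) | COC(=O)C(CC=C(C)C)C(=O)CCC=C(C)C | intermediate
5 | methyl 2,4-bis(3-methylbut-2-en-1-yl)-3,5-dioxohexanoate (stereoisomer mixture) | COC(=O)C(CC=C(C)C)C(=O)C(CC=C(C)C)C(C)=O | intermediate
6 | (2,4-dihydroxyphenyl)acetic acid | OC(=O)Cc1ccc(O)cc1O | starting material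
7 | 6-hydroxy-1-benzofuran-2(3H)-one | O=C1Cc2ccc(O)cc2O1 | intermediate
8 | 6-(methoxymethoxy)-1-benzofuran-2(3H)-one | O=C1Cc2ccc(OCOC)cc2O1 | intermediate
9 | 2-[2-hydroxy-4-(methoxymethoxy)phenyl]-N-methoxy-N-methylacetamide | CON(C)C(=O)Cc1ccc(OCOC)cc1O | intermediate
10 | 3-chloro-3-methylbut-1-yne | CC(C)(Cl)C#C | starting material
11 | N-methoxy-2-[4-(methoxymethoxy)-2-[(2-methylbut-3-yn-2-yl)oxy]phenyl]-N-methylacetamide | CON(C)C(=O)Cc1ccc(OCOC)cc1OC(C)(C)C#C | intermediate
12 | 2-[2-hydroxy-4-(methoxymethoxy)-3-(3-methylbuta-1,2-dien-1-yl)phenyl]-N-methoxy-N-methylacetamide (ortho-allenylphenol, not isolated) | CON(C)C(=O)Cc1ccc(OCOC)c(C=C=C(C)C)c1O | intermediate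
13 | N-methoxy-2-[5-(methoxymethoxy)-2,2-dimethyl-2H-chromen-8-yl]-N-methylacetamide | CON(C)C(=O)Cc1ccc(OCOC)c2c1OC(C)(C)C=C2 | intermediate
14 | methyl 8-[5-(methoxymethoxy)-2,2-dimethyl-2H-chromen-8-yl]-2,4-bis(3-methylbut-2-en-1-yl)-3,5,7-trioxooctanoate (stereoisomer mixture) | COC(=O)C(CC=C(C)C)C(=O)C(CC=C(C)C)C(=O)CC(=O)Cc1ccc(OCOC)c2c1OC(C)(C)C=C2 | intermediate
15 | 2-[5-(methoxymethoxy)-2,2-dimethyl-2H-chromen-8-yl]-1-[2,4,6-trihydroxy-3,5-bis(3-methylbut-2-en-1-yl)phenyl]ethan-1-one | CC(C)=CCc1c(O)c(CC=C(C)C)c(O)c(C(=O)Cc2ccc(OCOC)c3c2OC(C)(C)C=C3)c1O | intermediate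
16 | 3-(dimethylamino)-2-[5-(methoxymethoxy)-2,2-dimethyl-2H-chromen-8-yl]-1-[2,4,6-trihydroxy-3,5-bis(3-methylbut-2-en-1-yl)phenyl]prop-2-en-1-one (enaminone, alkene geometry not defined, not isolated) | CC(C)=CCc1c(O)c(CC=C(C)C)c(O)c(C(=O)C(=CN(C)C)c2ccc(OCOC)c3c2OC(C)(C)C=C3)c1O | intermediate
17 | 5,7-dihydroxy-3-[5-(methoxymethoxy)-2,2-dimethyl-2H-chromen-8-yl]-6,8-bis(3-methylbut-2-en-1-yl)-4H-chromen-4-one | CC(C)=CCc1c(O)c(CC=C(C)C)c2occ(-c3ccc(OCOC)c4c3OC(C)(C)C=C4)c(=O)c2c1O | intermediate
18 | Kanzonol L, 5,7-dihydroxy-3-(5-hydroxy-2,2-dimethyl-2H-chromen-8-yl)-6,8-bis(3-methylbut-2-en-1-yl)-4H-chromen-4-one | CC(C)=CCc1c(O)c(CC=C(C)C)c2occ(-c3ccc(O)c4c3OC(C)(C)C=C4)c(=O)c2c1O | target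

**Step count and risks**

Total steps: 12. Longest linear sequence: 9 steps (steps 4 to 12, from 6). The chain branch (steps 1 to 3) joins at step 9.

Steps most likely to fail:

1. Step 9. The strongly basic terminal carbanion of the trianion may take a proton from the arylacetyl methylene of the amide instead of adding to its carbonyl, so both partners would be returned on work-up. Fallback, from 13 back to 14: reduction of 13 with iBu2AlH (THF, −78 °C) should give 2-[5-(methoxymethoxy)-2,2-dimethyl-2H-chromen-8-yl]acetaldehyde F1. Aldol addition of the trianion of 5 to this aldehyde at −78 °C, where carbonyl addition should outrun proton transfer, should give methyl 7-hydroxy-8-[5-(methoxymethoxy)-2,2-dimethyl-2H-chromen-8-yl]-2,4-bis(3-methylbut-2-en-1-yl)-3,5-dioxooctanoate F2. Dess–Martin oxidation of its secondary alcohol (NaHCO3, CH2Cl2) returns to 14.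

2. Step 10. Closure onto the branched ester, which is partly tied up as its own enolate, may be slow enough for methoxide-induced retro-Claisen fragmentation of the chain, or aldol closure followed by dehydration to a non-aromatic cyclohexenone, to take over. Fallback, from 1 and 13 back to 15: ring A is closed on an unbranched chain and prenylated afterwards. Dianion acetylation of 1 as in step 3 should give methyl 3,5-dioxohexanoate F3. Its trianion (LiN(iPr)2, THF, 0 °C) is acylated with 13 to methyl 8-[5-(methoxymethoxy)-2,2-dimethyl-2H-chromen-8-yl]-3,5,7-trioxooctanoate F4. Claisen cyclisation of this unhindered triketo ester with NaOMe in MeOH, the directly precedented case, should give 2-[5-(methoxymethoxy)-2,2-dimethyl-2H-chromen-8-yl]-1-(2,4,6-trihydroxyphenyl)ethan-1-one F5. Double C-prenylation of the two free ring positions with 2 (aq. KOH, 0 °C) returns to 15, at the cost of a less selective alkylation.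

3. Step 12. During acidic MOM removal the ortho hydroxyls may add across the prenyl double bonds (chroman formation), or the chromene may be hydrated. Fallback, from 13 to 18: the MOM group is removed before any prenyl group is present. Treatment of 13 with HCl in MeOH at rt should give 2-(5-hydroxy-2,2-dimethyl-2H-chromen-8-yl)-N-methoxy-N-methylacetamide F6. As its lithium phenoxide (one further equivalent of LiN(iPr)2) this acylates the trianion of 5 to methyl 8-(5-hydroxy-2,2-dimethyl-2H-chromen-8-yl)-2,4-bis(3-methylbut-2-en-1-yl)-3,5,7-trioxooctanoate F7. NaOMe in MeOH then closes ring A to 2-(5-hydroxy-2,2-dimethyl-2H-chromen-8-yl)-1-[2,4,6-trihydroxy-3,5-bis(3-methylbut-2-en-1-yl)phenyl]ethan-1-one F8. Me2NCH(OMe)2 in THF at 60 °C closes ring C through 3-(dimethylamino)-2-(5-hydroxy-2,2-dimethyl-2H-chromen-8-yl)-1-[2,4,6-trihydroxy-3,5-bis(3-methylbut-2-en-1-yl)phenyl]prop-2-en-1-one F9 and arrives at 18 with no final acid step.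

**Further compounds**

F1 | step 9 | 2-[5-(methoxymethoxy)-2,2-dimethyl-2H-chromen-8-yl]acetaldehyde | O=CCc1ccc(OCOC)c2c1OC(C)(C)C=C2
F2 | step 9 | methyl 7-hydroxy-8-[5-(methoxymethoxy)-2,2-dimethyl-2H-chromen-8-yl]-2,4-bis(3-methylbut-2-en-1-yl)-3,5-dioxooctanoate (stereoisomer mixture) | COC(=O)C(CC=C(C)C)C(=O)C(CC=C(C)C)C(=O)CC(O)Cc1ccc(OCOC)c2c1OC(C)(C)C=C2
F3 | step 10 | methyl 3,5-dioxohexanoate | COC(=O)CC(=O)CC(C)=O
F4 | step 10 | methyl 8-[5-(methoxymethoxy)-2,2-dimethyl-2H-chromen-8-yl]-3,5,7-trioxooctanoate | COC(=O)CC(=O)CC(=O)CC(=O)Cc1ccc(OCOC)c2c1OC(C)(C)C=C2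
F5 | step 10 | 2-[5-(methoxymethoxy)-2,2-dimethyl-2H-chromen-8-yl]-1-(2,4,6-trihydroxyphenyl)ethan-1-one | O=C(Cc1ccc(OCOC)c2c1OC(C)(C)C=C2)c1c(O)cc(O)cc1O
F6 | step 12 | 2-(5-hydroxy-2,2-dimethyl-2H-chromen-8-yl)-N-methoxy-N-methylacetamide | CON(C)C(=O)Cc1ccc(O)c2c1OC(C)(C)C=C2
F7 | step 12 | methyl 8-(5-hydroxy-2,2-dimethyl-2H-chromen-8-yl)-2,4-bis(3-methylbut-2-en-1-yl)-3,5,7-trioxooctanoate (stereoisomer mixture) | COC(=O)C(CC=C(C)C)C(=O)C(CC=C(C)C)C(=O)CC(=O)Cc1ccc(O)c2c1OC(C)(C)C=C2
F8 | step 12 | 2-(5-hydroxy-2,2-dimethyl-2H-chromen-8-yl)-1-[2,4,6-trihydroxy-3,5-bis(3-methylbut-2-en-1-yl)phenyl]ethan-1-one | CC(C)=CCc1c(O)c(CC=C(C)C)c(O)c(C(=O)Cc2ccc(O)c3c2OC(C)(C)C=C3)c1O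
F9 | step 12 | 3-(dimethylamino)-2-(5-hydroxy-2,2-dimethyl-2H-chromen-8-yl)-1-[2,4,6-trihydroxy-3,5-bis(3-methylbut-2-en-1-yl)phenyl]prop-2-en-1-one | CC(C)=CCc1c(O)c(CC=C(C)C)c(O)c(C(=O)C(=CN(C)C)c2ccc(O)c3c2OC(C)(C)C=C3)c1O
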